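## Retrosynthetic overview

- The target is reached from its bis(O-methyl), tert-butyl ester protected form by one Lewis-acid deprotection; that precursor comes from the corresponding 3-substituted 5,8-dimethoxyisocoumarin by enantioselective hydrogenation of C3=C4, which sets 3R.
- The isocoumarin is disconnected at C4–C4a and C1–C8a in one operation: 3,6-dimethoxybenzyne is inserted into the CH2–C(O)CF3 bond of a trifluoromethyl 1,3-diketone that carries the complete side chain, and the enol oxygen then closes the pyranone ring with loss of fluoroform.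
- Enabling feature: the benzene ring (ring A) carries its two oxygens at C5 and C8, para to each other and flanking the fusion atoms C4a and C8a. Ring A is therefore symmetric about the C4a–C8a bond and maps onto a symmetric aryne. C1 and C3 of the pyranone ring (ring B) are 1,3-related through C4, which is a latent 1,3-dicarbonyl unit.
- The diketone comes from a methyl ketone by Claisen trifluoroacetylation. The methyl ketone comes from (R)-propylene oxide (source of the 2R carbinol centre), a ketal-protected Grignard reagent and mono-tert-butyl succinate.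
- Ring order: ring A is bought (2,5-dimethoxyphenol, taken to the silyl triflate aryne precursor in three steps); ring B is formed in the key step; the C3 stereocentre follows one step later.

Key step: step 8

Assumption: the antipode of the ruthenium NHC–diamine catalyst in step 9 is taken to be the one that leads to the 3R series (the series of (R)-O-methylmellein for the 3-methyl analogue); this is to be fixed by a trial on that model, and the antipodal ligand set is used if the sense is opposite.

## Route

Step 1
Reactants: 1 2,5-dimethoxyphenol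
Product: 2 2,5-dimethoxyphenyl N-(propan-2-yl)carbamate
Conditions: i-PrNCO (1.5 equiv), Et3N (0.2 equiv), CH2Cl2, 25 °C
Reagents that add atoms: isopropyl isocyanate, CC(C)N=C=O
Why: Base-catalysed addition of the phenol to the isocyanate (carbamoylation) installs a strong directing group for ortho-metalation that can later be removed under mild conditions.

Step 2
Reactants: 2 2,5-dimethoxyphenyl N-(propan-2-yl)carbamate
Product: 6 3,6-dimethoxy-2-(trimethylsilyl)phenyl N-(propan-2-yl)carbamate, via N-silyl carbamate 3 (not isolated), via aryllithium 4 (not isolated), via N-silyl C-silyl carbamate 5 (not isolated)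
Conditions: TBSOTf (1.1 equiv), TMEDA, Et2O, 0 to 25 °C; then n-BuLi (2.2 equiv), TMEDA, −78 °C; then TMSCl, −78 to 25 °C; aq. NaHSO4
Reagents that add atoms: chlorotrimethylsilane, C[Si](C)(C)Cl
Why: Directed ortho-metalation: after N-silylation in the flask the carbamate directs lithiation to C6, the only position that is ortho to the carbamate and also ortho to a methoxy group, the aryllithium is silylated on carbon, and the N–Si bond is hydrolysed on work-up.

Step 3
Reactants: 6 3,6-dimethoxy-2-(trimethylsilyl)phenyl N-(propan-2-yl)carbamate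
Product: 8 3,6-dimethoxy-2-(trimethylsilyl)phenyl trifluoromethanesulfonate, via phenol 7 (not isolated)
Conditions: DBU (1.5 equiv), Et2NH (1.3 equiv), MeCN, 40 °C; then PhNTf2 (1.5 equiv), 25 °C
Reagents that add atoms: N-phenylbis(trifluoromethanesulfonimide), O=S(=O)(N(c1ccccc1)S(=O)(=O)C(F)(F)F)C(F)(F)F
Why: DBU-induced E1cB cleavage of the N–H carbamate (the isocyanate is scavenged by diethylamine as a urea) frees the phenoxide, which is O-triflated in the same flask to give the ortho-silylaryl triflate aryne precursor.

Step 4
Reactants: 9 2-(2-bromoethyl)-2-methyl-1,3-dioxolane, 10 (R)-2-methyloxirane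
Product: 12 (2R)-5-(2-methyl-1,3-dioxolan-2-yl)pentan-2-ol, via Grignard reagent 11 (not isolated)
Conditions: Mg, THF, 25–30 °C; then CuI (10 mol %), 10, −30 to 0 °C; aq. NH4Cl
Reagents that add atoms: none
Why: Copper-catalysed SN2 opening of the terminal epoxide by the Grignard reagent at the unsubstituted carbon leaves the stereocentre of 10 untouched, so it is carried over as 2R.

Step 5
Reactants: 12 (2R)-5-(2-methyl-1,3-dioxolan-2-yl)pentan-2-ol, 13 4-tert-butoxy-4-oxobutanoic acid
Product: 14 tert-butyl (2R)-5-(2-methyl-1,3-dioxolan-2-yl)pentan-2-yl butanedioate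
Conditions: DCC (1.2 equiv), DMAP (0.1 equiv), CH2Cl2, 0 to 25 °C
Reagents that add atoms: none
Why: Steglich esterification acylates the secondary alcohol on oxygen without touching the C–O bond, so 2R is retained and the succinate is in place in a form that the later steps tolerate.

Step 6
Reactants: 14 tert-butyl (2R)-5-(2-methyl-1,3-dioxolan-2-yl)pentan-2-yl butanedioate
Product: 15 tert-butyl (2R)-6-oxoheptan-2-yl butanedioate
Conditions: PPTS (0.2 equiv), acetone/H2O 9:1, 55 °C
Reagents that add atoms: water, O
Why: Acid-catalysed acetal hydrolysis with a weak acid frees the methyl ketone under conditions that spare the tert-butyl ester and the secondary ester.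

Step 7
Reactants: 15 tert-butyl (2R)-6-oxoheptan-2-yl butanedioate
Product: 17 tert-butyl (2R)-9,9,9-trifluoro-6,8-dioxononan-2-yl butanedioate (largely enolised), via lithium enolate 16 (not isolated)
Conditions: LiN(SiMe3)2 (1.05 equiv), THF, −78 °C; then CF3CO2CH2CF3 (1.2 equiv), −78 °C; aq. HCl
Reagents that add atoms: 2,2,2-trifluoroethyl trifluoroacetate, O=C(OCC(F)(F)F)C(F)(F)F
Why: Crossed Claisen condensation: kinetic deprotonation occurs at the methyl group of the ketone (less hindered, and more acidic than the ester CH2 groups), and the enolate is C-trifluoroacetylated by the activated ester, whose tetrahedral adduct persists at −78 °C so that one equivalent of base suffices.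

Step 8
Reactants: 17 tert-butyl (2R)-9,9,9-trifluoro-6,8-dioxononan-2-yl butanedioate, 8 3,6-dimethoxy-2-(trimethylsilyl)phenyl trifluoromethanesulfonate
Product: 21 tert-butyl (2R)-5-(5,8-dimethoxy-1-oxo-1H-isochromen-3-yl)pentan-2-yl butanedioate, via aryne 18 (not isolated), via insertion product 19 (not isolated), via hemiketal 20 (not isolated)
Conditions: 8 (1.3 equiv), CsF (4 equiv), MeCN, 25 °C, then 60 °C
Reagents that add atoms: none
Why: Fluoride attacks silicon of 8 and triflate leaves, giving aryne 18, which is C-arylated by the caesium enolate of 17 at its central carbon; the aryl anion then adds (4-exo-trig) to the neighbouring, most electrophilic trifluoroacetyl carbonyl and the four-membered alkoxide fragments, so the aryne is inserted into the CH2–C(O)CF3 bond and both new C–C bonds (benzylic CH2–aryl and acyl–aryl) are present in 19. The closest known reaction type is the aryne acyl-alkylation (sigma-bond insertion) of 1,3-dicarbonyl compounds, and its continuation to isocoumarins with trifluoromethyl 1,3-diketones is a known reaction type that is applied here to a new aryne and diketone. Ring B closes by 6-exo-trig addition of the enolate oxygen of the benzyl ketone to the aryl trifluoromethyl ketone (hemiketal 20), and haloform-type expulsion of the CF3 anion, protonated to fluoroform, leaves the lactone carbonyl; the four-membered ring of the insertion is only transient. No stereocentre is formed, since C3 is sp2 in 21 and the remote 2R centre is not touched. Regioselectivity on the aryne is no issue because 18 is symmetric about the axis through its triple bond; transfer of the trifluoroacetyl rather than the alkanoyl group follows from the higher electrophilicity of the CF3 ketone, and O- rather than C-cyclisation is expected because the stabilised benzylic enolate is the one populated under the weakly basic fluoride conditions.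

Step 9
Reactants: 21 tert-butyl (2R)-5-(5,8-dimethoxy-1-oxo-1H-isochromen-3-yl)pentan-2-yl butanedioate
Product: 22 tert-butyl (2R)-5-[(3R)-5,8-dimethoxy-1-oxo-3,4-dihydro-1H-isochromen-3-yl]pentan-2-yl butanedioate
Conditions: Ru(2-methylallyl)2(cod) (5 mol %), 1,3-bis[(1S)-1-(naphthalen-1-yl)ethyl]imidazolinium tetrafluoroborate (10 mol %), KOtBu, (S,S)-1,2-diphenylethane-1,2-diamine (5 mol %), H2 (50 bar), toluene, 40 °C
Reagents that add atoms: none
Why: Enantioselective hydrogenation of the C3=C4 enol-lactone double bond of a 3-alkylisocoumarin by a chiral ruthenium NHC–diamine catalyst sets the C3 stereocentre under catalyst control (ligand antipode chosen for 3R), the remote 2R centre being too far away to influence the face.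

Step 10
Reactants: 22 tert-butyl (2R)-5-[(3R)-5,8-dimethoxy-1-oxo-3,4-dihydro-1H-isochromen-3-yl]pentan-2-yl butanedioate
Product: 23 4-{[(2R)-5-[(3R)-5,8-dihydroxy-1-oxo-3,4-dihydro-1H-isochromen-3-yl]pentan-2-yl]oxy}-4-oxobutanoic acid
Conditions: BBr3 (6 equiv), CH2Cl2, −78 to 0 °C; then ice-water, under argon
Reagents that add atoms: none
Why: Lewis-acid ether cleavage: BBr3 complexes the two aryl methyl ether oxygens and bromide demethylates them by SN2, the tert-butyl ester falls by ionisation to the tert-butyl cation, and the low temperature should spare the lactone and the secondary alkyl ester, with no stereocentre involved.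

## Compound list

1 | 2,5-dimethoxyphenol | COc1ccc(OC)c(O)c1 | starting material
2 | 2,5-dimethoxyphenyl N-(propan-2-yl)carbamate | COc1ccc(OC)c(OC(=O)NC(C)C)c1 | intermediate
3 | 2,5-dimethoxyphenyl N-(tert-butyldimethylsilyl)-N-(propan-2-yl)carbamate (not isolated) | COc1ccc(OC)c(OC(=O)N(C(C)C)[Si](C)(C)C(C)(C)C)c1 | intermediate
4 | 6-lithio derivative of 3, aryllithium (not isolated) | COc1ccc(OC)c(OC(=O)N(C(C)C)[Si](C)(C)C(C)(C)C)c1[Li] | intermediate
5 | 3,6-dimethoxy-2-(trimethylsilyl)phenyl N-(tert-butyldimethylsilyl)-N-(propan-2-yl)carbamate (not isolated) | COc1ccc(OC)c(OC(=O)N(C(C)C)[Si](C)(C)C(C)(C)C)c1[Si](C)(C)C | intermediate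
6 | 3,6-dimethoxy-2-(trimethylsilyl)phenyl N-(propan-2-yl)carbamate | COc1ccc(OC)c(OC(=O)NC(C)C)c1[Si](C)(C)C | intermediate
7 | 3,6-dimethoxy-2-(trimethylsilyl)phenol (not isolated) | COc1ccc(OC)c(O)c1[Si](C)(C)C | intermediate
8 | 3,6-dimethoxy-2-(trimethylsilyl)phenyl trifluoromethanesulfonate | COc1ccc(OC)c(OS(=O)(=O)C(F)(F)F)c1[Si](C)(C)C | intermediate
9 | 2-(2-bromoethyl)-2-methyl-1,3-dioxolane | CC1(CCBr)OCCO1 | starting material
10 | (R)-2-methyloxirane, (R)-propylene oxide | C[C@@H]1CO1 | starting material
11 | [2-(2-methyl-1,3-dioxolan-2-yl)ethyl]magnesium bromide (not isolated) | CC1(CC[Mg]Br)OCCO1 | intermediate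
12 | (2R)-5-(2-methyl-1,3-dioxolan-2-yl)pentan-2-ol | C[C@@H](O)CCCC1(C)OCCO1 | intermediate
13 | 4-tert-butoxy-4-oxobutanoic acid, mono-tert-butyl succinate | CC(C)(C)OC(=O)CCC(=O)O | starting material
14 | tert-butyl (2R)-5-(2-methyl-1,3-dioxolan-2-yl)pentan-2-yl butanedioate | C[C@@H](OC(=O)CCC(=O)OC(C)(C)C)CCCC1(C)OCCO1 | intermediate
15 | tert-butyl (2R)-6-oxoheptan-2-yl butanedioate | C[C@@H](OC(=O)CCC(=O)OC(C)(C)C)CCCC(C)=O | intermediate
16 | lithium enolate of 15 at the methyl terminus (not isolated) | C[C@@H](OC(=O)CCC(=O)OC(C)(C)C)CCCC(=C)O[Li] | intermediate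
17 | tert-butyl (2R)-9,9,9-trifluoro-6,8-dioxononan-2-yl butanedioate | C[C@@H](OC(=O)CCC(=O)OC(C)(C)C)CCCC(=O)CC(=O)C(F)(F)F | intermediate
18 | 3,6-dimethoxybenzyne (not isolated) | COC1=CC=C(OC)C#C1 | intermediate
19 | tert-butyl (2R)-7-[3,6-dimethoxy-2-(trifluoroacetyl)phenyl]-6-oxoheptan-2-yl butanedioate (not isolated) | C[C@@H](OC(=O)CCC(=O)OC(C)(C)C)CCCC(=O)Cc1c(OC)ccc(OC)c1C(=O)C(F)(F)F | intermediate
20 | tert-butyl (2R)-5-[1-hydroxy-5,8-dimethoxy-1-(trifluoromethyl)-1H-isochromen-3-yl]pentan-2-yl butanedioate, both C1 epimers (not isolated) | C[C@@H](OC(=O)CCC(=O)OC(C)(C)C)CCCC1=Cc2c(OC)ccc(OC)c2C(O)(C(F)(F)F)O1 | intermediate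
21 | tert-butyl (2R)-5-(5,8-dimethoxy-1-oxo-1H-isochromen-3-yl)pentan-2-yl butanedioate | C[C@@H](OC(=O)CCC(=O)OC(C)(C)C)CCCC1=Cc2c(OC)ccc(OC)c2C(=O)O1 | intermediate
22 | tert-butyl (2R)-5-[(3R)-5,8-dimethoxy-1-oxo-3,4-dihydro-1H-isochromen-3-yl]pentan-2-yl butanedioate | C[C@@H](OC(=O)CCC(=O)OC(C)(C)C)CCC[C@@H]1Cc2c(OC)ccc(OC)c2C(=O)O1 | intermediate
23 | 4-{[(2R)-5-[(3R)-5,8-dihydroxy-1-oxo-3,4-dihydro-1H-isochromen-3-yl]pentan-2-yl]oxy}-4-oxobutanoic acid | C[C@H](CCC[C@@H]1Cc2c(O)ccc(O)c2C(=O)O1)OC(=O)CCC(=O)O | target

## Summary

Total step count: 10.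
Longest linear sequence: 7 steps (steps 4 to 10, from 9 and 10 to 23). The aryne branch (steps 1 to 3) joins at step 8.

## Steps most likely to fail

**Step 8.** Several processes can divert the cascade:
- O-arylation of the stabilised enolate, or slow capture of the doubly ortho-substituted aryne.
- Intramolecular aldol attack of the side-chain enolate of 19 on the trifluoroacetyl group (C-cyclisation to a naphthol) instead of O-cyclisation.
- Stalling at the hemiketal stage because the CF3 anion is lost slowly.
- A second arylation of the benzylic position.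

The fallback sets out from 17 and comes back at 21, and replaces the aryne insertion by copper catalysis. Commercial 2,5-dimethoxybenzoic acid is lithiated ortho to the carboxylate, at the position that is also flanked by the 5-methoxy group (s-BuLi, TMEDA, THF, −78 °C), and quenched with I2 to give 2-iodo-3,6-dimethoxybenzoic acid F1. Heating F1 with 17, CuI (10 mol %) and K3PO4 in DMF at 90 °C should give 21 by the known domino sequence: Hurtley-type C-arylation of the 1,3-diketone, retro-Claisen loss of the trifluoroacetyl group and lactonisation of the carboxylate onto the remaining ketone.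

**Step 9.** Hydrogenation of the trisubstituted C3=C4 bond may be slow next to the peri methoxy group at C5, and the facial selectivity on this longer 3-alkyl chain may be insufficient.

The fallback sets out from 21 and comes back at 22, and replaces asymmetric catalysis by unselective reduction and separation. Hydrogenation over 10% Pd/C (H2, 1 atm, EtOAc, 25 °C) should give 22 together with its C3 epimer, tert-butyl (2R)-5-[(3S)-5,8-dimethoxy-1-oxo-3,4-dihydro-1H-isochromen-3-yl]pentan-2-yl butanedioate F2. The two are separated by preparative HPLC on a cellulose-based chiral stationary phase, and 22 is carried on.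

**Step 10.** BBr3 may cleave the secondary alkyl ester or open the lactone, may leave the non-chelated C5 methyl ether partly intact, and the free hydroquinone may be oxidised by air during work-up.

The fallback sets out from 22 and comes back at 23, and replaces the Lewis acid by an oxidative demethylation. CF3CO2H in CH2Cl2 (0 to 25 °C) removes the tert-butyl group to give 4-{[(2R)-5-[(3R)-5,8-dimethoxy-1-oxo-3,4-dihydro-1H-isochromen-3-yl]pentan-2-yl]oxy}-4-oxobutanoic acid F3. (NH4)2Ce(NO3)6 in MeCN/H2O at 0 °C then oxidises the 1,4-dimethoxyarene to the quinone 4-{[(2R)-5-[(3R)-1,5,8-trioxo-3,4,5,8-tetrahydro-1H-isochromen-3-yl]pentan-2-yl]oxy}-4-oxobutanoic acid F4. Reduction with Na2S2O4 in EtOAc/H2O at 25 °C gives the hydroquinone 23.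

## Further compounds

F1 | step 8 | 2-iodo-3,6-dimethoxybenzoic acid | COc1ccc(OC)c(C(=O)O)c1I
F2 | step 9 | tert-butyl (2R)-5-[(3S)-5,8-dimethoxy-1-oxo-3,4-dihydro-1H-isochromen-3-yl]pentan-2-yl butanedioate | C[C@@H](OC(=O)CCC(=O)OC(C)(C)C)CCC[C@H]1Cc2c(OC)ccc(OC)c2C(=O)O1
F3 | step 10 | 4-{[(2R)-5-[(3R)-5,8-dimethoxy-1-oxo-3,4-dihydro-1H-isochromen-3-yl]pentan-2-yl]oxy}-4-oxobutanoic acid | C[C@@H](OC(=O)CCC(=O)O)CCC[C@@H]1Cc2c(OC)ccc(OC)c2C(=O)O1
F4 | step 10 | 4-{[(2R)-5-[(3R)-1,5,8-trioxo-3,4,5,8-tetrahydro-1H-isochromen-3-yl]pentan-2-yl]oxy}-4-oxobutanoic acid | C[C@@H](OC(=O)CCC(=O)O)CCC[C@@H]1CC2=C(C(=O)O1)C(=O)C=CC2=O
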